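A small charge shows how the clock runs. The theta run, with 0.0079 M of starting material, stands at 5 % of target after 0.667 h. As a fraction of the charge it climbs at 0.180 h⁻¹ up to 1.00 h, then at 0.300 h⁻¹ from 1.50 h to 2.50 h, a faster slope. So the curve opens with a lag. The beta run, with 1.3 M, shows the lag too: 0 % at 0.417 h.

in all of them: partner 1.38 M; precatalyst 0.46 mM
- theta: starting material 0.0079 M; second substrate 0.92 M; run made earlier
- beta: starting material 1.3 M; second substrate 0.92 M; run made earlier
- north: starting material 0.015 M; second substrate 0.920 M; time 12 h
- south-west: starting material 0.050 M; second substrate 0.920 M; time 12 h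
- north-west: starting material 0.15 M; second substrate 0.920 M; time 12 h
- east: starting material 0.50 M; second substrate 0.920 M; time 12 h
- north-east: starting material 1.5 M; second substrate 0.920 M; time 12 h

| run | time / h | target / % |
|---|---|---|
| theta | 0.667 | 5 |
| theta | 1.00 | 11 |
| theta | 1.50 | 24 |
| theta | 2.50 | 54 |
| theta | 4.00 | 81 |
| theta | 6.00 | 95 |
| theta | 8.00 | 94 |
| beta | 0.417 | 0 |
| beta | 1.33 | 11 |
| beta | 2.50 | 39 |
| beta | 4.00 | 69 |
| beta | 5.00 | 76 |
| beta | 6.00 | 86 |
| beta | 8.00 | 92 |

(readings scatter by 2 percentage points)

- the analysis behind the earlier runs scatters by 2 percentage points, standard deviation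
- "hardly changes" means that all values lie within two and a half points (for a concentration: within two and a half percent of the largest)
- a step back or a flat step of under half a point counts as no turn

1. amount of target at the end, in percent of the starting material charged for north, south-west, north-west, east, north-east, in this order
2. the course of these numbers from the first flask to the last (hardly changes / rises, then falls / rises all the way / falls, then rises / falls all the way)

Beta bends near 4.00 h, at 69 %. I treat its tail as first order in what is still to come, so the rest decays exponentially in closed form. The readings at 4.00 h and 6.00 h give a rate constant of 0.397 h⁻¹, a reading with their scatter. Carried forward from 6.00 h, that tail stands at 98.7 % after 12 h.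

But I assume each target takes one partner. North-east then has 92.0 % as its level: the target that the partner charge can pay for, in percent of the starting material charged, the partner ceiling. That is lower than the clock allows, so I call the partner the limiting reagent in north-east. By my reckoning beta's tail, laid over north-east, reaches the ceiling at 7.41 h, earlier than 12 h, so I draw the north-east curve flat from there. East has a ceiling above the whole charge. So I put the four smaller flasks at 98.7 % and north-east at 92.0 %.

The forecast differs: 95 %, 95 %, 95 %, 94.5 %, 93 %, and hardly changes, in its words “I expect about 95% throughout”.

The flasks give 100 %, 100 %, 100 %, 100 % and 84.5 %; the row falls all the way.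

    starting material + free catalyst ⇌ catalyst intermediate A (K = 10.8 M⁻¹, k = 4900 M⁻¹ h⁻¹)
    partner + catalyst intermediate A → free catalyst + target (k = 9750 M⁻¹ h⁻¹)
    second substrate + free catalyst ⇌ catalyst intermediate B (K = 3.49 M⁻¹, k = 66200 M⁻¹ h⁻¹)
    partner + catalyst intermediate B → free catalyst + second product (k = 4730 M⁻¹ h⁻¹)
    partner + precatalyst → free catalyst + spent reagent (k = 0.109 M⁻¹ h⁻¹)
    2 second substrate → self-condensation product (k = 3.46 M⁻¹ h⁻¹)

North-east ends 7.5 percentage points under its ceiling of 92.0 %, with partner at 0.00854 % of its charge, and its 0.112 M of second product is 7.46 % of the starting material charged. In north, the second substrate's first half-life by self-condensation alone, 0.157 h, is shorter than its 3.1 h by the forward step to catalyst intermediate B at 0.117 h. East, with a partner ceiling of 276 %, ends at 100 % of target with 54.3 % of its partner left.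

The earlier runs and the new flask come from a simulation from invented constants.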